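The earlier runs and the new flask were computed on assumed constants; the scatter is artificial.

A small charge of Z is the place to start, so count turnovers: each Z + L → D spends one Z and one X. The west run is the asked flask, followed so far.

in all of them: X 0.40 M
- west: Q 0.24 M; Z 0.24 M; the very flask that is asked about, followed so far
- flask: Q 0.240 M; Z 0.240 M; time 80 min

- west (time / min: E / %, D / %): 0.833: 1.3, 10.8; 2.50: 4.5, 27.8; 5.00: 7.4, 45.0; 6.00: 8.7, 49.6; 10.0: 11.7, 58.6; 12.0: 13.2, 59.9; 15.0: 13.6, 59.5

(standard deviation of a reading: 0.3 percentage points)

- the earlier runs were read with a standard deviation of 0.3 percentage points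
- steps under discussion: E <-> G; Q + L -> E; Z + L -> D; X <-> L; Q <-> J

1. ratio of E to D at 20 s
2. ratio of E to D at 80 min
3. which of E and D there is more of at 80 min

1. Take C, the share of X that Z can pay for in this flask, as Z's charge over X's: 60.0%. This is the limiting-reagent count. The west readings of D, 59.9% at 12.0 min and 59.5% at 15.0 min, stand 0.1 percentage points and 0.5 points below C, read with a standard deviation of 0.3 points.

2. Count the time. The first west reading gives a rate k, (E + D)/t, of 0.145 /min, so a half-life h of 4.77 min. At that rate, 80 min holds 16.8 half-lives, far longer than h, so my estimate for this flask is hardly any X left at 80 min.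

3. Define the pool P, the share of X that ends as E or G: the smaller of what Z leaves over and what Q's charge pays for through Q + L → E, 40.0%. Here Q's charge pays for 60.0%, more than P.

4. My reckoning: D leads, since C is more than P. G was not read, so for E/D at 80 min the count gives a ceiling, P/C, 0.667, and no value. For E/D at 20 s, take the first west reading, at 0.833 min: 0.120, with its scatter.

5. The forecast gave 0.13 at 20 s, 0.35 at 80 min and D ahead: “I guess E ≈ 20%, so the ratio is about 0.35, quite uncertain.”

6. The flask gives 0.164 at 20 s and 0.148 at 80 min, with D ahead: E 8.90%, D 60.0%.

    E ⇌ G (K = 3.50, k = 0.00230 /s)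
    Q + L → E (k = 3.80 /M/s)
    Z + L → D (k = 23.0 /M/s)
    X ⇌ L (K = 0.0530, k = 0.00270 /s)
    Q ⇌ J (K = 1.10, k = 0.00150 /s)

E and G in this flask relax by E ⇌ G alone, both ways together, with a half-life of 3.91 min, short against 80 min. Taking K of that step as G/E, P shares out to E at P/(1 + K), 8.89%, and the flask holds G at 31.1%.

In a neighbour flask with 0.060 M of Z, what Q's charge pays for is less than what Z leaves over, so P is 60.0% and C is 15.0%, which gives E/D of 0.889. That flask gives 0.890, with E 13.4%, G 46.6% and D 15.0%.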